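**Retrosynthetic overview**

- Rings: A is the outer 2,4,6-trihydroxyphenoxy ring. B is the middle ring (ether O at C-1 and C-3, OH at C-5). C has ether O at C-1, OH at C-2, C-4 and C-6, and ring D at C-3. D is the C-bound 2,4,6-trihydroxyphenyl ring.
- Feature: the oxygens on C-4 of ring A, C-5 of ring B and C-4 of ring D each sit on a carbon flanked by two ring CH groups. Once these three oxygens are deleted, those carbons carry the only aryl C–H bonds of the tetramer with no ortho neighbour.
- Disconnections: (i) seven O–CH3 bonds (BBr3, last); (ii) the three C–O bonds just named, all at once, by iridium C–H borylation and oxidation; (iii) the C–D biaryl bond (Suzuki–Miyaura on a ring C bromide placed by NBS); (iv) the two diaryl ether bonds (CuI couplings on 1-bromo-3-iodobenzene, C–I before C–Br).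
- No ring is built. All four benzene rings are bought and joined in the order A–B, B–C, C–D, so bromination and biaryl coupling never meet a free, easily oxidised phenol.
- Methyl ethers protect throughout, because they survive every step and add no aryl C–H that iridium could attack.

Key step: step 5

Assumption: the target has no stereocentre and its C–D axis is not stereogenic (ring D is symmetric about it), so no stereocontrol is planned; 2,4,6-trimethoxyphenol and 1-bromo-3-iodobenzene are taken as catalogue chemicals.

**Step 1**
Reactants: 1 2,6-dimethoxyphenol; 2 1-bromo-3-iodobenzene (1.3 equiv)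
Product: 3 2-(3-bromophenoxy)-1,3-dimethoxybenzene
Conditions: CuI (10 mol %), picolinic acid (20 mol %), K3PO4 (2 equiv), DMSO, 80 °C, Ar
Reagents that add atoms: none
Why: Ligand-accelerated Ullmann diaryl ether synthesis, in which the monovalent copper phenoxide attacks the C–I bond much faster than the C–Br bond, so ring B should be etherified once (a statistical mixture, as from 1,3-dibromobenzene, is avoided) and the bromide is kept for step 2; the picolinic acid system accepts di-ortho-substituted phenols.

**Step 2**
Reactants: 3 2-(3-bromophenoxy)-1,3-dimethoxybenzene; 4 2,4,6-trimethoxyphenol (1.3 equiv)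
Product: 5 1-(2,6-dimethoxyphenoxy)-3-(2,4,6-trimethoxyphenoxy)benzene
Conditions: CuI (20 mol %), picolinic acid (40 mol %), K3PO4 (2 equiv), DMSO, 105 °C, Ar
Reagents that add atoms: none
Why: Second Ullmann-type C–O coupling, now at the remaining unhindered aryl bromide at higher temperature; electron-rich di-ortho-methoxy phenoxides are the classical nucleophiles for phlorethol methyl ethers, and air is excluded because this phenoxide is easily oxidised.

**Step 3**
Reactants: 5 1-(2,6-dimethoxyphenoxy)-3-(2,4,6-trimethoxyphenoxy)benzene
Product: 6 1-(3-bromo-2,4,6-trimethoxyphenoxy)-3-(2,6-dimethoxyphenoxy)benzene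
Conditions: NBS (1.0 equiv), MeCN, −20 to 0 °C, dark
Reagents that add atoms: N-bromosuccinimide, O=C1CCC(=O)N1Br
Why: Electrophilic aromatic bromination, in which the two equivalent CH positions of ring C are ortho, ortho and para to three methoxy groups and so far more nucleophilic than any CH of ring A (two methoxy donors) or ring B (two weaker aryloxy donors), while the first bromine deactivates ring C towards a second.

**Step 4**
Reactants: 6 1-(3-bromo-2,4,6-trimethoxyphenoxy)-3-(2,6-dimethoxyphenoxy)benzene; 7 (2,6-dimethoxyphenyl)boronic acid (2 equiv, in two portions)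
Product: 8 1-(2,6-dimethoxyphenoxy)-3-[3-(2,6-dimethoxyphenyl)-2,4,6-trimethoxyphenoxy]benzene
Conditions: Pd2(dba)3 (2.5 mol %), SPhos (10 mol %), K3PO4 (3 equiv), toluene, 100 °C, Ar
Reagents that add atoms: none
Why: Suzuki–Miyaura coupling with the bulky, electron-rich biarylphosphine SPhos, a system suited to tetra-ortho-substituted biaryls; methoxy groups are small ortho substituents, the low-water medium and the excess of 7 offset protodeboronation, and no atropisomers can arise because ring D is symmetric.

**Step 5**
Reactants: 8 1-(2,6-dimethoxyphenoxy)-3-[3-(2,6-dimethoxyphenyl)-2,4,6-trimethoxyphenoxy]benzene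
Product: 10 3-(4-hydroxy-2,6-dimethoxyphenoxy)-5-[3-(4-hydroxy-2,6-dimethoxyphenyl)-2,4,6-trimethoxyphenoxy]phenol, via tris(pinacol boronate) 9 (not isolated)
Conditions: (a) B2pin2 (2.0 equiv), [Ir(OMe)(cod)]2 (5 mol %), 4,4'-di-tert-butyl-2,2'-bipyridine (10 mol %), THF, 80 °C (sealed), Ar; evaporate; (b) Oxone (2KHSO5·KHSO4·K2SO4, about 4 equiv of KHSO5), acetone/H2O, 0 °C to rt, 10–15 min; aq NaHSO3
Reagents that add atoms: bis(pinacolato)diboron, CC1(C)OB(OC1(C)C)B1OC(C)(C)C(C)(C)O1 (its atoms stay only in 9); potassium peroxymonosulfate KHSO5 from Oxone, [K+].OOS(=O)(=O)[O-] (the three new oxygen atoms)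
Why: Precatalyst, bipyridine and B2pin2 form a trivalent iridium tris(boryl) complex that cleaves an aryl C–H bond and releases the aryl boronate by C–B reductive elimination, the HBpin formed re-entering the cycle; peroxymonosulfate then adds to each boron, and a 1,2-shift of the aryl group from boron to oxygen followed by hydrolysis gives the phenol at the same carbon. The closest known reaction type is the one-pot iridium C–H borylation/Oxone oxidation that turns 1,3-disubstituted and 1,2,3-trisubstituted arenes into 3,5-disubstituted and 3,4,5-trisubstituted phenols, for which 1,3-dialkoxy- and 1,2,3-trialkoxybenzenes are established substrates. No ring is closed and no stereocentre is made. The step needs site selectivity among eleven aryl C–H bonds: the crowded iridium centre does not reach a C–H next to a substituent, and in 8 H-3/H-5 of rings A and D lie next to a methoxy group, H-2, H-4 and H-6 of ring B lie next to an aryloxy group, and the single H of ring C lies between two methoxy groups, so only H-4 of A, H-5 of B and H-4 of D remain. Because the three rings react independently and no fourth site is open, the borylation is self-limiting and can be pushed with surplus boron. The oxidant is kept close to the boron content and quenched after minutes to spare the para-aryloxyphenol formed on ring A.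

**Step 6**
Reactants: 10 3-(4-hydroxy-2,6-dimethoxyphenoxy)-5-[3-(4-hydroxy-2,6-dimethoxyphenyl)-2,4,6-trimethoxyphenoxy]phenol
Product: 11 3-[3-hydroxy-5-(2,4,6-trihydroxyphenoxy)phenoxy]biphenyl-2,2',4,4',6,6'-hexol (CNP0260439.0)
Conditions: BBr3 (15 equiv, 1 M in CH2Cl2), CH2Cl2, −78 °C to rt, Ar; degassed H2O, 0 °C; EtOAc extraction, Sephadex LH-20 (MeOH)
Reagents that add atoms: none
Why: Lewis-acid ether cleavage, in which BBr3 binds each methoxy oxygen and bromide removes the methyl group by SN2, whereas the two diaryl ether bonds and the biaryl bond offer no sp3 carbon and should survive; the three free phenols only consume extra reagent, and degassed work-up guards the air-sensitive polyphenol.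

**Compound list**

1 | 2,6-dimethoxyphenol | COc1cccc(OC)c1O | starting material
2 | 1-bromo-3-iodobenzene | Brc1cccc(I)c1 | starting material
3 | 2-(3-bromophenoxy)-1,3-dimethoxybenzene | COc1cccc(OC)c1Oc1cccc(Br)c1 | intermediate
4 | 2,4,6-trimethoxyphenol | COc1cc(OC)c(O)c(OC)c1 | starting material
5 | 1-(2,6-dimethoxyphenoxy)-3-(2,4,6-trimethoxyphenoxy)benzene | COc1cccc(OC)c1Oc1cccc(Oc2c(OC)cc(OC)cc2OC)c1 | intermediate
6 | 1-(3-bromo-2,4,6-trimethoxyphenoxy)-3-(2,6-dimethoxyphenoxy)benzene | COc1cccc(OC)c1Oc1cccc(Oc2c(OC)cc(OC)c(Br)c2OC)c1 | intermediate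
7 | (2,6-dimethoxyphenyl)boronic acid | COc1cccc(OC)c1B(O)O | starting material
8 | 1-(2,6-dimethoxyphenoxy)-3-[3-(2,6-dimethoxyphenyl)-2,4,6-trimethoxyphenoxy]benzene | COc1cccc(OC)c1Oc1cccc(Oc2c(OC)cc(OC)c(-c3c(OC)cccc3OC)c2OC)c1 | intermediate
9 | tris(pinacol boronate) of 8, with 4,4,5,5-tetramethyl-1,3,2-dioxaborolan-2-yl groups at C-4 of ring A, C-5 of ring B and C-4 of ring D | COc1cc(B2OC(C)(C)C(C)(C)O2)cc(OC)c1Oc1cc(B2OC(C)(C)C(C)(C)O2)cc(Oc2c(OC)cc(OC)c(-c3c(OC)cc(B4OC(C)(C)C(C)(C)O4)cc3OC)c2OC)c1 | intermediate
10 | 3-(4-hydroxy-2,6-dimethoxyphenoxy)-5-[3-(4-hydroxy-2,6-dimethoxyphenyl)-2,4,6-trimethoxyphenoxy]phenol | COc1cc(O)cc(OC)c1Oc1cc(O)cc(Oc2c(OC)cc(OC)c(-c3c(OC)cc(O)cc3OC)c2OC)c1 | intermediate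
11 | 3-[3-hydroxy-5-(2,4,6-trihydroxyphenoxy)phenoxy]biphenyl-2,2',4,4',6,6'-hexol | Oc1cc(Oc2c(O)cc(O)cc2O)cc(Oc2c(O)cc(O)c(-c3c(O)cc(O)cc3O)c2O)c1 | target

**Step count**

Total step count: 6.
Longest linear sequence: 6 (steps 1 to 6; the route is linear).

**Steps most likely to fail**

**Step 5.**
- What may go wrong: the third borylation may stall on these electron-rich, slowly reacting rings, so that partly borylated material persists. Forcing may bring in some borylation next to a methoxy group. Surplus peroxymonosulfate may oxidise the ring A para-aryloxyphenol with loss of the aryl ether.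
- Fallback (sets out from 4, comes back at 11): the three oxygens are bought instead of installed. 3,5-Dibromoanisole is etherified at both bromides with 4 (CuI, picolinic acid, K3PO4, DMSO, 105 °C) to give 1-methoxy-3,5-bis(2,4,6-trimethoxyphenoxy)benzene F1. NBS in MeCN is used in deficit because the two outer rings are equivalent, and unreacted F1 is recycled; this gives 1-(3-bromo-2,4,6-trimethoxyphenoxy)-3-methoxy-5-(2,4,6-trimethoxyphenoxy)benzene F2. Suzuki–Miyaura coupling with (2,4,6-trimethoxyphenyl)boronic acid under the conditions of step 4 gives the decamethyl ether of the target F3. BBr3 as in step 6 then cleaves all ten methyl ethers to 11.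

**Step 4.**
- What may go wrong: protodeboronation of the di-ortho-methoxy boronic acid may outrun the slow transmetalation and reductive elimination at a palladium centre that must carry two di-ortho-substituted aryl groups. Hydrodebromination of the bromide may then take over.
- Fallback (sets out from 6, comes back at 8): Negishi coupling. 1,3-Dimethoxybenzene is lithiated between its methoxy groups (n-BuLi, THF, 0 °C to rt) to (2,6-dimethoxyphenyl)lithium F4. ZnCl2 converts this into (2,6-dimethoxyphenyl)zinc chloride F5. This is coupled with 6 using Pd2(dba)3 and RuPhos in THF at 70 °C, a combination known for tetra-ortho-substituted biaryls. The arylzinc transmetalates without base or water, which closes the protodemetalation channel.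

**Step 6.**
- What may go wrong: cleavage may stop short when partly demethylated boron phenoxides precipitate from CH2Cl2. The free polyphenol may also oxidise in air or bind irreversibly to the stationary phase during purification.
- Fallback (sets out from 10, comes back at 11): trap and release. The crude product of the BBr3 cleavage is not purified but acetylated (Ac2O, pyridine, rt) to 3-[3-acetoxy-5-(2,4,6-triacetoxyphenoxy)phenoxy]biphenyl-2,2',4,4',6,6'-hexayl hexaacetate F6. This ester is air-stable and can be chromatographed on silica, where under-cleaved material is removed. Acid-catalysed methanolysis (catalytic AcCl in degassed MeOH, rt to 40 °C) followed by evaporation then releases 11 without ever forming air-sensitive phenoxides.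

**Further compounds**

F1 | step 5 | 1-methoxy-3,5-bis(2,4,6-trimethoxyphenoxy)benzene | COc1cc(Oc2c(OC)cc(OC)cc2OC)cc(Oc2c(OC)cc(OC)cc2OC)c1
F2 | step 5 | 1-(3-bromo-2,4,6-trimethoxyphenoxy)-3-methoxy-5-(2,4,6-trimethoxyphenoxy)benzene | COc1cc(Oc2c(OC)cc(OC)cc2OC)cc(Oc2c(OC)cc(OC)c(Br)c2OC)c1
F3 | step 5 | decamethyl ether of the target, 1-methoxy-3-(2,4,6-trimethoxyphenoxy)-5-[2,4,6-trimethoxy-3-(2,4,6-trimethoxyphenyl)phenoxy]benzene | COc1cc(Oc2c(OC)cc(OC)cc2OC)cc(Oc2c(OC)cc(OC)c(-c3c(OC)cc(OC)cc3OC)c2OC)c1
F4 | step 4 | (2,6-dimethoxyphenyl)lithium | [Li]c1c(OC)cccc1OC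
F5 | step 4 | (2,6-dimethoxyphenyl)zinc chloride | Cl[Zn]c1c(OC)cccc1OC
F6 | step 6 | 3-[3-acetoxy-5-(2,4,6-triacetoxyphenoxy)phenoxy]biphenyl-2,2',4,4',6,6'-hexayl hexaacetate | CC(=O)Oc1cc(Oc2c(OC(C)=O)cc(OC(C)=O)cc2OC(C)=O)cc(Oc2c(OC(C)=O)cc(OC(C)=O)c(-c3c(OC(C)=O)cc(OC(C)=O)cc3OC(C)=O)c2OC(C)=O)c1
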